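Compound numbers used in all sections: 1 (3,4,5-trimethoxyphenyl)acetylene; 2 propargylic amine (not isolated); 3 (3,4,5-trimethoxyphenyl)allene; 4 (E)-but-2-enal; 5 (Z)-2-iodobut-2-enal; 6 (Z)-2-iodobut-2-en-1-ol; 7 tigloyl chloride; 8 (Z)-2-iodobut-2-enyl tiglate; 9 (Z)-2-(tigloyloxymethyl)but-2-enoic acid; 10 target. Atoms C1–C3 are the propenyl chain (C1 stereogenic); C1'–C4' are the butenoate chain (C1' carboxyl, C4' methyl).

## The problem

Target 10 is an acyclic diester on a ready-made 1,2,3-trimethoxybenzene ring. (S)-1-(3,4,5-Trimethoxyphenyl)prop-2-en-1-ol is acylated by (Z)-2-(hydroxymethyl)but-2-enoic acid, whose primary hydroxyl carries an (E)-2-methylbut-2-enoyl (tigloyl) group. The only stereocenter, C1, is benzylic to an electron-rich ring, allylic to the terminal C2=C3 vinyl group and O-acylated. It ionizes easily, and each ionization means racemization or a 1,3-shift of the acyloxy group to C3, which is downhill because the alkene then conjugates with the ring. No other stereocenter can control C1, so it must be set by a catalyst, ideally in the step that forms the C1–O bond and late in the route. The central acid has a Z-trisubstituted C2'=C3' alkene with the C4' methyl cis to the carboxyl group (angelate-type, the less stable arrangement), so any reversible nucleophilic addition at C3' would deliver the E isomer. The same unit is a Baylis–Hillman-type allylic ester: a nucleophilic amine or phosphine adding at C3' can expel tiglate from the CH2 group on C2'. The feature that opens the key step is the array aryl–C1(H)(O-acyl)–C2H=C3H2. It is exactly the branched adduct of a carboxylic acid O–H across the C1=C2 bond of a 1-arylpropa-1,2-diene (O to C1, H to C2), and ring positions 2 and 6 flanking C1 are unsubstituted.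

## Retrosynthesis

**10 ⇒ 3 + 9.** The C1–O and C2–H bonds are cut together, so 10 is the adduct of acid 9 across the aryl-substituted double bond of allene 3. Compared with the acyl C–O cut (esterifying a resolved alcohol), this makes the stereocenter, the vinyl group and the fragment union in one catalytic step. The step has no leaving group, runs near neutral, and is the last one, so the labile ester is never carried forward. The precursors are an achiral C12 cumulene and an achiral C10 acid. The forward step must give branched regioselectivity and ligand-controlled enantioselectivity, and must leave the allylic tigloyl ester of 9 alone.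

**9 ⇒ 8.** The C1'–C2' bond is cut: the carboxyl group comes from CO and water, and the geometry from alkenyl iodide 8. Standard Horner–Wadsworth–Emmons olefination, or allylic transposition of a Baylis–Hillman-type secondary ester, would favour the E geometry. Oxidative addition and CO insertion are stereoretentive, so iodine cis to methyl in 8 becomes carboxyl cis to methyl in 9. The carbonylation must outrun any reaction of palladium with the allylic ester.

**8 ⇒ 6 + 7; 6 ⇒ 5 ⇒ 4.** The tigloyl ester bond is made before the carboxyl group exists, by acylating iodo alcohol 6 with tigloyl chloride 7, so no second acid function competes. Alcohol 6 comes from aldehyde 5 by 1,2-reduction, and 5 from commercial (E)-but-2-enal 4 by α-iodination (C2–I bond). The geometry of 4 is inherited: methyl trans to formyl in 4 means methyl cis to iodine in 5.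

**3 ⇒ 1.** The terminal C2=C3 bond of the allene is cut; the CH2 carbon comes from formaldehyde in a Crabbé homologation of commercial alkyne 1 through propargylic amine 2. This is one step, against three for a resolved allylic alcohol.

## Roads not taken

Alternative 1: The acyl C–O bond is cut. Acid 9 is esterified with (S)-1-(3,4,5-trimethoxyphenyl)prop-2-en-1-ol A1, obtained by kinetic resolution of racemic alcohol A2 (vinyl Grignard addition to 3,4,5-trimethoxybenzaldehyde A3). The forward key step is a carbodiimide/DMAP esterification. This is the route most chemists would draw first. It sets the stereocenter in a separate operation that discards half of the material, and it carries the ionizable free alcohol A1 through isolation. It also activates 9 in the presence of a nucleophilic acyl-transfer catalyst, which can add at C3' and expel tiglate or scramble the Z alkene. The chosen plan joins the same two halves and sets C1 in one step, with one step instead of three on the aryl side.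

Alternative 2: The same C1–O bond is formed from an allyl electrophile: (E)-3-(3,4,5-trimethoxyphenyl)prop-2-en-1-yl methyl carbonate A4 is substituted by the carboxylate of 9 under iridium–phosphoramidite catalysis. The forward key step is an enantioselective, branched-selective allylic esterification. It needs a leaving group (A4 takes extra steps from the cinnamic acid) and a stoichiometric carboxylate salt of base-sensitive 9. The carboxylate in the product is itself a leaving group for the same allyliridium intermediate, so the step is reversible. With this electron-rich ring, reversibility drains toward the racemate and the conjugated linear ester A5. In the chosen rhodium hydride manifold the allyl intermediate is entered by hydrometalation of an allene, a path the product cannot re-enter, and no stoichiometric base is present.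

Alternative 3: The central acid is built on a preformed ester by Morita–Baylis–Hillman chemistry. Acrylate A6 of alcohol A1 reacts with acetaldehyde A7 to give adduct A8, and SN2' transposition with tiglate moves the oxygen to the CH2 group. The forward key step is this allylic transposition. It delivers mainly the E isomer A9, because the transposed enoate keeps its ester planar only when the cis substituent on C3' is hydrogen, so the geometry is wrong. It also leaves a labile 1-arylallyl ester for a long time with a nucleophilic amine and still needs resolved A1. The chosen plan takes the Z geometry stereospecifically from an alkenyl iodide.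

Key step: step 6

Remark on the chemistry: both antipodes of DIOP are commercial. The route is written with (S,S)-DIOP on the assumption that it leads to the S configuration at C1 of an aryl allene; the mirror-image ligand is to be used if configurational correlation of 10 shows the opposite sense.

## Route

Step 1
Reactants: 1 (3,4,5-trimethoxyphenyl)acetylene (5-ethynyl-1,2,3-trimethoxybenzene)
Product: 3 (3,4,5-trimethoxyphenyl)allene [1,2,3-trimethoxy-5-(propa-1,2-dien-1-yl)benzene], via propargylic amine 2 (not isolated)
Conditions: (CH2O)n (2.5 equiv), Cy2NH (1.8 equiv), CuI (copper iodide, 0.5 equiv), 1,4-dioxane, reflux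
Reagents that add atoms: paraformaldehyde (reacts as formaldehyde), C=O
Why: Crabbé homologation: the copper acetylide of 1 adds to the iminium ion from formaldehyde and Cy2NH (Mannich step) to give 2, which under copper catalysis transfers a cyclohexyl α-hydrogen to the aryl-bearing alkyne carbon (1,5-hydride shift) and fragments to the allene and an imine; aryl acetylenes are standard substrates and the methoxy groups are inert.

Step 2
Reactants: 4 (E)-but-2-enal (crotonaldehyde)
Product: 5 (Z)-2-iodobut-2-enal
Conditions: I2 (1.5 equiv), K2CO3 (1.2 equiv), DMAP (0.2 equiv), THF/H2O 1:1, 0 °C to rt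
Reagents that add atoms: iodine, II
Why: Amine-catalysed α-iodination of an enal (Baylis–Hillman-type addition of DMAP at C3, iodination of the enolate at C2, E1cB loss of DMAP); the elimination should place methyl trans to formyl and hence cis to iodine, the Z geometry that the target needs.

Step 3
Reactants: 5 (Z)-2-iodobut-2-enal
Product: 6 (Z)-2-iodobut-2-en-1-ol
Conditions: NaBH4, CeCl3·7H2O, MeOH, 0 °C
Reagents that add atoms: none
Why: Luche 1,2-reduction; the cerium-modified borohydride attacks only the carbonyl group, so the alkenyl C–I bond and the alkene geometry should be untouched.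

Step 4
Reactants: 6 (Z)-2-iodobut-2-en-1-ol; 7 (E)-2-methylbut-2-enoyl chloride (tigloyl chloride)
Product: 8 (Z)-2-iodobut-2-en-1-yl (E)-2-methylbut-2-enoate
Conditions: pyridine (2 equiv), DMAP (5 mol%), CH2Cl2, 0 °C to rt
Reagents that add atoms: none
Why: Standard acylation of a primary allylic alcohol by an acid chloride; the E geometry of the tigloyl unit is the thermodynamic one, the alkenyl iodide is inert, and no second carboxyl group is yet present to compete.

Step 5
Reactants: 8 (Z)-2-iodobut-2-en-1-yl (E)-2-methylbut-2-enoate
Product: 9 (Z)-2-({[(E)-2-methylbut-2-enoyl]oxy}methyl)but-2-enoic acid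
Conditions: Pd(OAc)2 (5 mol%), PPh3 (10 mol%), CO (1 atm), H2O (10 equiv), Et3N (3 equiv), DMF, 40 °C; then 1 M HCl
Reagents that add atoms: carbon monoxide, [C-]#[O+]; water, O
Why: Palladium-catalysed hydroxycarbonylation of an alkenyl iodide: oxidative addition of the C–I bond to zerovalent palladium (formed in situ) and CO insertion both proceed with retention, and water/Et3N cleave the acylpalladium, so carboxyl ends up cis to methyl as iodine was; C–I oxidative addition is far faster than ionization of the allylic tigloyl ester, and the CO atmosphere should intercept the alkenylpalladium before β-acyloxy elimination.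

Step 6
Reactants: 3 (3,4,5-trimethoxyphenyl)allene; 9 (Z)-2-({[(E)-2-methylbut-2-enoyl]oxy}methyl)but-2-enoic acid
Product: 10 (S)-1-(3,4,5-trimethoxyphenyl)prop-2-en-1-yl (Z)-2-({[(E)-2-methylbut-2-enoyl]oxy}methyl)but-2-enoate
Conditions: [Rh(cod)Cl]2 (2.5 mol%), (S,S)-DIOP (6 mol%), Cs2CO3 (5 mol%), 3 (1.3 equiv), ClCH2CH2Cl, 0 °C; chromatography on Et3N-deactivated silica
Reagents that add atoms: none
Why: The O–H bond of 9 adds oxidatively to the monovalent rhodium–DIOP complex to give a trivalent rhodium hydride carboxylate, which hydrometalates allene 3 with hydride delivery to the central carbon C2 and so forms a trivalent rhodium allyl carboxylate. C–O bond formation at the aryl-bearing terminus C1, presumably from the σ-allyl bound through CH2 via a six-membered transition state that includes the carboxylate, releases the branched ester and returns monovalent rhodium. The closest known reaction type is the rhodium/diphosphine-catalysed enantioselective addition of carboxylic acids to monosubstituted allenes to give branched allylic esters. No ring is closed. The single new stereocenter C1 is set by the catalyst: the twofold-symmetric DIOP differentiates the two faces of the allyl unit in the C–O bond-forming step, and because the allyl intermediate can equilibrate by π–σ–π interconversion the result should not depend on which allene face was hydrometalated. The step needs branched over linear regioselectivity, enantioface selectivity, and chemoselectivity for the allene over the two trisubstituted alkenes and the allylic tigloyl ester of 9. The branched preference is inherent to this rhodium manifold and the free ring positions 2 and 6 keep C1 accessible. Trisubstituted electron-poor alkenes should not insert into the Rh–H bond, and the absence of a leaving group and of stoichiometric base, together with 0 °C, should limit re-ionization of the product.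

## Compound list

1 | (3,4,5-trimethoxyphenyl)acetylene (5-ethynyl-1,2,3-trimethoxybenzene) | C#Cc1cc(OC)c(OC)c(OC)c1 | starting material
2 | N,N-dicyclohexyl-3-(3,4,5-trimethoxyphenyl)prop-2-yn-1-amine | COc1cc(C#CCN(C2CCCCC2)C2CCCCC2)cc(OC)c1OC | intermediate
3 | (3,4,5-trimethoxyphenyl)allene [1,2,3-trimethoxy-5-(propa-1,2-dien-1-yl)benzene] | C=C=Cc1cc(OC)c(OC)c(OC)c1 | intermediate
4 | (E)-but-2-enal | C/C=C/C=O | starting material
5 | (Z)-2-iodobut-2-enal | C/C=C(\I)C=O | intermediate
6 | (Z)-2-iodobut-2-en-1-ol | C/C=C(\I)CO | intermediate
7 | (E)-2-methylbut-2-enoyl chloride | C/C=C(\C)C(Cl)=O | starting material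
8 | (Z)-2-iodobut-2-en-1-yl (E)-2-methylbut-2-enoate | C/C=C(\I)COC(=O)/C(C)=C/C | intermediate
9 | (Z)-2-({[(E)-2-methylbut-2-enoyl]oxy}methyl)but-2-enoic acid | C/C=C(\C(O)=O)COC(=O)/C(C)=C/C | intermediate
10 | (S)-1-(3,4,5-trimethoxyphenyl)prop-2-en-1-yl (Z)-2-({[(E)-2-methylbut-2-enoyl]oxy}methyl)but-2-enoate | C=C[C@H](OC(=O)/C(=C\C)COC(=O)/C(C)=C/C)c1cc(OC)c(OC)c(OC)c1 | target

## Step count and risks

Total steps: 6. Longest linear sequence: 5 (4 → 5 → 6 → 8 → 9 → 10); the aryl branch is 2 steps (1 → 3 → 10).

**Step 6 (key step).** Four things are most likely to go wrong: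
- Loss of regiocontrol, either by C–O bond formation at C3 or by later re-ionization and 1,3-transposition of the acyloxy group, because conjugation with the electron-rich ring rewards it.
- Weaker enantioface discrimination for an aryl-substituted allyl unit than for the alkyl cases on which this reaction type rests.
- Ionization of the product on acidic silica.
- Capture of the allylic tigloyl ester of 9 by phosphine or by rhodium.

Fallback (sets out from acid 9, comes back at target 10): vinylmagnesium bromide adds to 3,4,5-trimethoxybenzaldehyde F1 (purchased) to give racemic 1-(3,4,5-trimethoxyphenyl)prop-2-en-1-ol F2. Acylation with vinyl acetate under a lipase (Candida antarctica lipase B) should leave (S)-1-(3,4,5-trimethoxyphenyl)prop-2-en-1-ol F3 unreacted, while the R enantiomer is removed as (R)-1-(3,4,5-trimethoxyphenyl)prop-2-en-1-yl acetate F4. Acid 9 is converted with 1-chloro-N,N,2-trimethylprop-1-en-1-amine under neutral conditions into (Z)-2-({[(E)-2-methylbut-2-enoyl]oxy}methyl)but-2-enoyl chloride F5. This acylates F3 in CH2Cl2/pyridine at −20 °C, without a nucleophilic acyl-transfer catalyst, to give 10.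

**Step 5.** Zerovalent palladium may ionize the allylic tigloyl ester of the substrate or of the product carboxylate, leading to loss of tiglate or Z/E scrambling through π–σ–π interconversion. The alkenylpalladium may also undergo β-acyloxy elimination if CO insertion is slow.

Fallback (sets out from iodo alcohol 6, comes back at acid 9): 6 is deprotonated with n-BuLi and then treated with t-BuLi (2 equiv) in Et2O at −78 °C for iodine–lithium exchange; the alkenyllithium keeps its configuration. Quenching with CO2 and acidifying gives (Z)-2-(hydroxymethyl)but-2-enoic acid F6. Excess tigloyl chloride 7 in pyridine/CH2Cl2 acylates the hydroxyl and, transiently, the carboxyl group to give the mixed anhydride (Z)-2-({[(E)-2-methylbut-2-enoyl]oxy}methyl)but-2-enoic (E)-2-methylbut-2-enoic anhydride F7. Aqueous NaHCO3/pyridine hydrolyses this in the same flask to 9 and tiglic acid, which is removed by sublimation or chromatography. No palladium touches the allylic ester.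

**Step 1.** The sequence may stall at the propargylic amine stage if the hydride-transfer fragmentation is slow, and the arylallene may oligomerize under copper at reflux.

Fallback (sets out from alkyne 1, comes back at allene 3): lithiation of 1 (n-BuLi, THF, −78 °C) and addition to paraformaldehyde gives 3-(3,4,5-trimethoxyphenyl)prop-2-yn-1-ol F8. A Mitsunobu reaction with 2-nitrobenzenesulfonylhydrazide (PPh3, DEAD, THF, −15 °C) gives 2-nitro-N-[3-(3,4,5-trimethoxyphenyl)prop-2-yn-1-yl]benzenesulfonohydrazide F9. On warming to rt this loses the sulfinic acid to give [3-(3,4,5-trimethoxyphenyl)prop-2-yn-1-yl]diazene F10, whose retro-ene loss of N2 gives 3 (Myers allene synthesis), with no copper and no heating.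

Further compounds
F1 | step 6 | 3,4,5-trimethoxybenzaldehyde | COc1cc(C=O)cc(OC)c1OC
F2 | step 6 | racemic 1-(3,4,5-trimethoxyphenyl)prop-2-en-1-ol | C=CC(O)c1cc(OC)c(OC)c(OC)c1
F3 | step 6 | (S)-1-(3,4,5-trimethoxyphenyl)prop-2-en-1-ol | C=C[C@H](O)c1cc(OC)c(OC)c(OC)c1
F4 | step 6 | (R)-1-(3,4,5-trimethoxyphenyl)prop-2-en-1-yl acetate | C=C[C@@H](OC(C)=O)c1cc(OC)c(OC)c(OC)c1
F5 | step 6 | (Z)-2-({[(E)-2-methylbut-2-enoyl]oxy}methyl)but-2-enoyl chloride | C/C=C(\C(Cl)=O)COC(=O)/C(C)=C/C
F6 | step 5 | (Z)-2-(hydroxymethyl)but-2-enoic acid | C/C=C(\C(O)=O)CO
F7 | step 5 | (Z)-2-({[(E)-2-methylbut-2-enoyl]oxy}methyl)but-2-enoic (E)-2-methylbut-2-enoic anhydride | C/C=C(\C(=O)OC(=O)/C(C)=C/C)COC(=O)/C(C)=C/C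
F8 | step 1 | 3-(3,4,5-trimethoxyphenyl)prop-2-yn-1-ol | OCC#Cc1cc(OC)c(OC)c(OC)c1
F9 | step 1 | 2-nitro-N-[3-(3,4,5-trimethoxyphenyl)prop-2-yn-1-yl]benzenesulfonohydrazide | NN(CC#Cc1cc(OC)c(OC)c(OC)c1)S(=O)(=O)c1ccccc1[N+](=O)[O-]
F10 | step 1 | [3-(3,4,5-trimethoxyphenyl)prop-2-yn-1-yl]diazene | N=NCC#Cc1cc(OC)c(OC)c(OC)c1
A1 | alternative 1 | (S)-1-(3,4,5-trimethoxyphenyl)prop-2-en-1-ol | C=C[C@H](O)c1cc(OC)c(OC)c(OC)c1
A2 | alternative 1 | racemic 1-(3,4,5-trimethoxyphenyl)prop-2-en-1-ol | C=CC(O)c1cc(OC)c(OC)c(OC)c1
A3 | alternative 1 | 3,4,5-trimethoxybenzaldehyde | COc1cc(C=O)cc(OC)c1OC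
A4 | alternative 2 | (E)-3-(3,4,5-trimethoxyphenyl)prop-2-en-1-yl methyl carbonate | COC(=O)OC/C=C/c1cc(OC)c(OC)c(OC)c1
A5 | alternative 2 | (E)-3-(3,4,5-trimethoxyphenyl)prop-2-en-1-yl (Z)-2-({[(E)-2-methylbut-2-enoyl]oxy}methyl)but-2-enoate | C/C=C(\C(=O)OC/C=C/c1cc(OC)c(OC)c(OC)c1)COC(=O)/C(C)=C/C
A6 | alternative 3 | (S)-1-(3,4,5-trimethoxyphenyl)prop-2-en-1-yl prop-2-enoate | C=C[C@H](OC(=O)C=C)c1cc(OC)c(OC)c(OC)c1
A7 | alternative 3 | acetaldehyde | CC=O
A8 | alternative 3 | (S)-1-(3,4,5-trimethoxyphenyl)prop-2-en-1-yl 3-hydroxy-2-methylidenebutanoate (mixture at C3 of the acid) | C=C[C@H](OC(=O)C(=C)C(C)O)c1cc(OC)c(OC)c(OC)c1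
A9 | alternative 3 | (S)-1-(3,4,5-trimethoxyphenyl)prop-2-en-1-yl (E)-2-({[(E)-2-methylbut-2-enoyl]oxy}methyl)but-2-enoate | C=C[C@H](OC(=O)/C(=C/C)COC(=O)/C(C)=C/C)c1cc(OC)c(OC)c(OC)c1
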